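**Plan**

- Retrosynthesis: the acetate is removed and the C2 hydroxyl is traced back to a C2 bromide. The C4 carbonyl is taken back to C4–H of a 1-naphthol. The C1–C2 and C2–C3 bonds of the quinone ring are then cut together, which takes out C2 as a dibromocarbene carbon and leaves the silyl enol ether of a 2-alkylindan-1-one. The side chain is cut at its ring–CH2 bond, and the indanone at its aryl–C(=O) and aryl–CH2 bonds.
- Enabling feature: C2 of the quinone ring (the carbon bearing OH) lies between the carbonyl carbon C1 and the chain-bearing C3. Without it the ring is the five-membered ring of an indan-1-one (indanone C1 = carbonyl, C2 = chain carbon, C3 = benzylic CH2) fused to the trimethoxybenzene ring. Carbonyl, chain and arene are then already in the right order, and C2 is the only enolisable position.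
- Forward order: the benzene ring is bought; the five-membered ring is closed by acylation and Nazarov cyclisation (steps 1–2); the chain is joined by aza-enolate opening of an epoxide (steps 3–4); the five-membered ring is expanded to the six-membered ring by carbene insertion (step 6); oxidation to the quinone, Br→OH exchange and acetylation follow (steps 7–9).
- Stereochemistry: the single (S) centre comes from (S)-propylene oxide, which is opened at its CH2 carbon. The C–O bond at the stereocentre is never broken afterwards; only O–Si and O–acyl bonds are made and cleaved.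

Key step: step 6

Remark on the chemistry: 4,5,7-trimethoxyindan-1-one is not assumed to be purchasable and is made in two steps. Ring carbons that are stereogenic only in passing (C2 of indanone 10, the two cyclopropane carbons of 14) are left unspecified, because they become sp2 later. Hydroxy ketone 10 is drawn and used as its open form, although part of it may sit as the cyclic hemiketal.

**Route**

Step 1
Reactants: 1 1,2,4-trimethoxybenzene; 2 3-chloropropanoyl chloride
Product: 3 3-chloro-1-(2,4,5-trimethoxyphenyl)propan-1-one
Conditions: AlCl3 (1.1 equiv), CH2Cl2, −10 → 0 °C; ice/1 M HCl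
Reagents that add atoms: none
Why: Friedel–Crafts acylation should take place at C5 of 1, the position para to one methoxy group and ortho to another that is not flanked on both sides, and the low temperature should keep the methoxy group ortho to the new ketone from Lewis-acid demethylation.

Step 2
Reactants: 3 3-chloro-1-(2,4,5-trimethoxyphenyl)propan-1-one
Product: 5 4,5,7-trimethoxyindan-1-one, via aryl vinyl ketone 4 (not isolated)
Conditions: conc. H2SO4, 85 °C; poured onto ice
Reagents that add atoms: none
Why: Loss of HCl should give enone 4, whose O-protonated form closes by 4π-conrotatory Nazarov cyclisation onto the only unsubstituted ortho carbon, which is the standard sulfuric-acid route from aryl 2-chloroethyl ketones to methoxy-substituted indan-1-ones.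

Step 3
Reactants: 5 4,5,7-trimethoxyindan-1-one
Product: 6 4,5,7-trimethoxyindan-1-one N,N-dimethylhydrazone
Conditions: Me2NNH2 (5 equiv), AcOH (cat.), EtOH, 4 Å MS, reflux
Reagents that add atoms: N,N-dimethylhydrazine, CN(C)N
Why: Acid-catalysed condensation with removal of water should give the hydrazone, which is needed because its aza-enolate opens epoxides cleanly whereas the ketone enolate does not.

Step 4
Reactants: 6 4,5,7-trimethoxyindan-1-one N,N-dimethylhydrazone; 7 (S)-propylene oxide
Product: 10 2-[(S)-2-hydroxypropyl]-4,5,7-trimethoxyindan-1-one (mixture of C2 epimers), via lithiated hydrazone 8 (not isolated), via hydrazone alkoxide 9 (not isolated)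
Conditions: LDA (1.1 equiv), THF, 0 °C; 7 (1.5 equiv), 0 °C → rt; then 2 M HCl, THF/H2O, rt
Reagents that add atoms: water, O
Why: Metalated dimethylhydrazones are established nucleophiles for SN2 opening of terminal epoxides at the CH2 carbon (aza-enolate alkylation), so the C–O bond of the stereocentre is untouched and (S)-7 should give the (S)-carbinol, aqueous acid then hydrolyses the hydrazone, and the uncontrolled ring centre at C2 is erased in step 5.

Step 5
Reactants: 10 2-[(S)-2-hydroxypropyl]-4,5,7-trimethoxyindan-1-one
Product: 11 triethylsilyl enol ether of 2-[(S)-2-(triethylsilyloxy)propyl]-4,5,7-trimethoxyindan-1-one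
Conditions: TESOTf (2.5 equiv), Et3N (4 equiv), CH2Cl2, 0 °C → rt; pentane, cold aq. NaHCO3; used crude
Reagents that add atoms: triethylsilyl trifluoromethanesulfonate, CC[Si](CC)(CC)OS(=O)(=O)C(F)(F)F
Why: The silyl triflate with triethylamine should silylate the secondary alcohol and, by soft enolisation of the aryl ketone, form the silyl enol ether across C1=C2, the only regioisomer possible because C2 is the sole enolisable position.

Step 6
Reactants: 11 triethylsilyl enol ether of 2-[(S)-2-(triethylsilyloxy)propyl]-4,5,7-trimethoxyindan-1-one; 12 bromoform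
Product: 16 2-bromo-5,6,8-trimethoxy-3-[(S)-2-(triethylsilyloxy)propyl]naphthalen-1-ol, via dibromocarbene 13 (not isolated), via dibromocyclopropane 14 (not isolated), via bromonaphthalenone 15 (not isolated)
Conditions: KOtBu (2.5 equiv), pentane, −30 °C; 12 (1.3 equiv) added slowly, → rt; cold 0.5 M HCl to pH 5
Reagents that add atoms: none
Why: tert-Butoxide α-eliminates HBr from bromoform to give dibromocarbene 13, which adds as an electrophile in a concerted [2+1] cheletropic cycloaddition to the electron-rich C1=C2 enol ether bond of 11 and so forms both new C–C bonds of cyclopropane 14. The siloxy oxygen then drives a disrotatory 2π-electrocyclic opening of the cyclopropane with loss of the endo bromide, which cleaves the former C1–C2 bond, turns the bicyclo[3.1.0] unit into a six-membered ring and, after loss of the silyl group from oxygen, gives 2-bromo-4H-naphthalen-1-one 15, which tautomerises to naphthol 16. The closest known reaction type is the dihalocarbene one-carbon ring expansion of cyclic ketone silyl enol ethers to 2-halo enones, which for indan-1-ones ends in 2-halo-1-naphthols. The three-membered ring closes by cycloaddition and the six-membered ring arises by ring expansion and not by cyclisation, so no arene carbon has to act as a nucleophile. No stereocentre is set, because the two cyclopropane centres are transient and the side-chain centre is remote and untouched. The step needs chemoselectivity for the enol ether over the trimethoxybenzene ring and a single site of insertion, and these are secured by the far higher nucleophilicity of the silyl enol ether and by the single enolisable position of the indanone.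

Step 7
Reactants: 16 2-bromo-5,6,8-trimethoxy-3-[(S)-2-(triethylsilyloxy)propyl]naphthalen-1-ol
Product: 17 2-bromo-5,6,8-trimethoxy-3-[(S)-2-(triethylsilyloxy)propyl]-1,4-naphthoquinone
Conditions: Fremy's salt (2.5 equiv), KH2PO4 buffer (pH 6), acetone/H2O, rt
Reagents that add atoms: potassium nitrosodisulfonate (Fremy's salt), [K+].[K+].[O]N(S(=O)(=O)[O-])S(=O)(=O)[O-]
Why: In this Teuber oxidation the naphthoxyl radical should couple with a second nitrosodisulfonate radical at the free para carbon C4 and collapse to the 1,4-quinone, while bromine blocks C2 against ortho-quinone formation and the reagent, which attacks only free phenols, leaves the para-dimethoxy-substituted ring alone.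

Step 8
Reactants: 17 2-bromo-5,6,8-trimethoxy-3-[(S)-2-(triethylsilyloxy)propyl]-1,4-naphthoquinone
Product: 19 2-hydroxy-3-[(S)-2-hydroxypropyl]-5,6,8-trimethoxy-1,4-naphthoquinone, via potassium quinonolate 18 (not isolated)
Conditions: KOH (5 equiv), THF/H2O, 50 °C, N2; then 2 M HCl to pH 1, rt
Reagents that add atoms: potassium hydroxide, [K+].[OH-]
Why: Hydroxide should add at C2 and expel bromide (addition–elimination at a vinylogous acyl bromide) to give the stabilised quinonolate 18, which resists further attack, and the acidic work-up then protonates it and cleaves the triethylsilyl ether at the O–Si bond without touching the stereocentre.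

Step 9
Reactants: 19 2-hydroxy-3-[(S)-2-hydroxypropyl]-5,6,8-trimethoxy-1,4-naphthoquinone
Product: 21 2-hydroxy-3-[(S)-2-acetoxypropyl]-5,6,8-trimethoxy-1,4-naphthoquinone (CNP0321270.1), via diacetate 20 (not isolated)
Conditions: Ac2O (3 equiv), pyridine, DMAP (0.1 equiv), CH2Cl2, 0 °C → rt; then H2O, rt
Reagents that add atoms: acetic anhydride, CC(=O)OC(C)=O
Why: DMAP-catalysed acetylation esterifies the secondary alcohol with retention, and although the acidic C2 hydroxyl is acetylated as well, that enol acetate is a vinylogous mixed anhydride and should be hydrolysed selectively during the aqueous pyridine/DMAP quench while the alkyl acetate survives.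

**Compound list**

1 | 1,2,4-trimethoxybenzene | COc1ccc(OC)c(OC)c1 | starting material
2 | 3-chloropropanoyl chloride | O=C(Cl)CCCl | starting material
3 | 3-chloro-1-(2,4,5-trimethoxyphenyl)propan-1-one | COc1cc(OC)c(cc1OC)C(=O)CCCl | intermediate
4 | 1-(2,4,5-trimethoxyphenyl)prop-2-en-1-one (aryl vinyl ketone, not isolated) | C=CC(=O)c1cc(OC)c(OC)cc1OC | intermediate
5 | 4,5,7-trimethoxyindan-1-one | COc1cc(OC)c2c(c1OC)CCC2=O | intermediate
6 | 4,5,7-trimethoxyindan-1-one N,N-dimethylhydrazone | COc1cc(OC)c2c(c1OC)CCC2=NN(C)C | intermediate
7 | (S)-propylene oxide ((S)-2-methyloxirane) | C[C@H]1CO1 | starting material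
8 | lithiated hydrazone (aza-enolate of 6, not isolated) | COc1cc(OC)c2c(c1OC)CC=C2N([Li])N(C)C | intermediate
9 | lithium alkoxide of the 2-[(S)-2-hydroxypropyl] hydrazone (not isolated) | COc1cc(OC)c2c(c1OC)CC(C[C@H](C)O[Li])C2=NN(C)C | intermediate
10 | 2-[(S)-2-hydroxypropyl]-4,5,7-trimethoxyindan-1-one (C2 epimers) | COc1cc(OC)c2c(c1OC)CC(C[C@H](C)O)C2=O | intermediate
11 | triethylsilyl enol ether of 2-[(S)-2-(triethylsilyloxy)propyl]-4,5,7-trimethoxyindan-1-one (4,6,7-trimethoxy-3-(triethylsilyloxy)-2-[(S)-2-(triethylsilyloxy)propyl]-1H-indene) | COc1cc(OC)c2c(c1OC)CC(C[C@H](C)O[Si](CC)(CC)CC)=C2O[Si](CC)(CC)CC | intermediate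
12 | bromoform | BrC(Br)Br | starting material
13 | dibromocarbene (not isolated) | Br[C]Br | intermediate
14 | gem-dibromocyclopropane adduct of 11, CBr2 bridging indanone C1 and C2 (not isolated) | COc1cc(OC)c2c(c1OC)CC3(C[C@H](C)O[Si](CC)(CC)CC)C(Br)(Br)C23O[Si](CC)(CC)CC | intermediate
15 | 2-bromo-5,6,8-trimethoxy-3-[(S)-2-(triethylsilyloxy)propyl]-4H-naphthalen-1-one (not isolated) | COc1cc(OC)c2c(c1OC)CC(C[C@H](C)O[Si](CC)(CC)CC)=C(Br)C2=O | intermediate
16 | 2-bromo-5,6,8-trimethoxy-3-[(S)-2-(triethylsilyloxy)propyl]naphthalen-1-ol | COc1cc(OC)c2c(O)c(Br)c(C[C@H](C)O[Si](CC)(CC)CC)cc2c1OC | intermediate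
17 | 2-bromo-5,6,8-trimethoxy-3-[(S)-2-(triethylsilyloxy)propyl]-1,4-naphthoquinone | COc1cc(OC)c2c(c1OC)C(=O)C(C[C@H](C)O[Si](CC)(CC)CC)=C(Br)C2=O | intermediate
18 | potassium salt of 2-hydroxy-5,6,8-trimethoxy-3-[(S)-2-(triethylsilyloxy)propyl]-1,4-naphthoquinone (not isolated) | COc1cc(OC)c2c(c1OC)C(=O)C(C[C@H](C)O[Si](CC)(CC)CC)=C([O-])C2=O.[K+] | intermediate
19 | 2-hydroxy-3-[(S)-2-hydroxypropyl]-5,6,8-trimethoxy-1,4-naphthoquinone | COc1cc(OC)c2c(c1OC)C(=O)C(C[C@H](C)O)=C(O)C2=O | intermediate
20 | 2-acetoxy-3-[(S)-2-acetoxypropyl]-5,6,8-trimethoxy-1,4-naphthoquinone (not isolated) | COc1cc(OC)c2c(c1OC)C(=O)C(C[C@H](C)OC(C)=O)=C(OC(C)=O)C2=O | intermediate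
21 | 2-hydroxy-3-[(S)-2-acetoxypropyl]-5,6,8-trimethoxy-1,4-naphthoquinone (CNP0321270.1) | COc1cc(OC)c2c(c1OC)C(=O)C(C[C@H](C)OC(C)=O)=C(O)C2=O | target

**Step count and risks**

Total step count: 9. Longest linear sequence: 9 steps, from 1,2,4-trimethoxybenzene.

The three steps judged most likely to fail are steps 6, 4 and 5.

Step 6. The silyl enol ether may be cleaved by tert-butoxide before the carbene is captured, and the product naphthoxide may react further with excess carbene (Reimer–Tiemann-type attack at C4). The fallback sets out from 11 and generates the carbene without any alkoxide. Sodium trichloroacetate in refluxing DME decarboxylates to dichlorocarbene F1, which should cyclopropanate 11 to the dichlorocyclopropane F2. At the reaction temperature F2 should open through 2-chloro-4H-naphthalen-1-one F3 to the 2-chloronaphthol F4. Fremy's salt, as in step 7, should then give the chloroquinone F5. KOH followed by HCl, as in step 8, replaces chloride by hydroxyl through 18 and removes the silyl group, so the fallback comes back to the route at 19.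

Step 4. The hindered aza-enolate may open the epoxide sluggishly, and the γ-hydroxy hydrazone or ketone may cyclise to a hemiketal or dihydrofuran during acidic hydrolysis. The fallback sets out from 5 and builds the chain by an aldol sequence. LDA (THF, −78 °C) gives the lithium enolate F6, which adds to commercial (S)-2-(tert-butyldimethylsilyloxy)propanal; an AcOH quench gives the β-hydroxy ketone F7. MsCl/Et3N (CH2Cl2, 0 °C → rt) converts it through the mesylate F8 into the exocyclic enone F9. Hydrogenation (H2, Pd/C, EtOAc) gives the saturated silyl ether F10, and HF·pyridine (THF) frees the alcohol, so the fallback comes back to the route at 10.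

Step 5. The cyclic hemiketal tautomer may be silylated in place of the open hydroxy ketone, enolisation at the hindered C2–H may be incomplete, and the enol ether may hydrolyse during isolation. The fallback sets out from 10 and separates the two silylations. TESCl/imidazole (DMF) should silylate only the secondary alcohol of the open form and give the mono-silyl ether F11. KHMDS (THF, −78 °C) then forms the potassium enolate F12 by hard deprotonation, and trapping with TESCl brings the fallback back to the route at 11.

Further compounds
F1 | step 6 | dichlorocarbene | Cl[C]Cl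
F2 | step 6 | gem-dichlorocyclopropane adduct of 11 | COc1cc(OC)c2c(c1OC)CC3(C[C@H](C)O[Si](CC)(CC)CC)C(Cl)(Cl)C23O[Si](CC)(CC)CC
F3 | step 6 | 2-chloro-5,6,8-trimethoxy-3-[(S)-2-(triethylsilyloxy)propyl]-4H-naphthalen-1-one | COc1cc(OC)c2c(c1OC)CC(C[C@H](C)O[Si](CC)(CC)CC)=C(Cl)C2=O
F4 | step 6 | 2-chloro-5,6,8-trimethoxy-3-[(S)-2-(triethylsilyloxy)propyl]naphthalen-1-ol | COc1cc(OC)c2c(O)c(Cl)c(C[C@H](C)O[Si](CC)(CC)CC)cc2c1OC
F5 | step 6 | 2-chloro-5,6,8-trimethoxy-3-[(S)-2-(triethylsilyloxy)propyl]-1,4-naphthoquinone | COc1cc(OC)c2c(c1OC)C(=O)C(C[C@H](C)O[Si](CC)(CC)CC)=C(Cl)C2=O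
F6 | step 4 | lithium enolate of 4,5,7-trimethoxyindan-1-one | COc1cc(OC)c2c(c1OC)CC=C2O[Li]
F7 | step 4 | 2-[(2S)-2-(tert-butyldimethylsilyloxy)-1-hydroxypropyl]-4,5,7-trimethoxyindan-1-one (diastereomer mixture) | COc1cc(OC)c2c(c1OC)CC(C(O)[C@H](C)O[Si](C)(C)C(C)(C)C)C2=O
F8 | step 4 | methanesulfonate of F7 | COc1cc(OC)c2c(c1OC)CC(C(OS(C)(=O)=O)[C@H](C)O[Si](C)(C)C(C)(C)C)C2=O
F9 | step 4 | (E)-2-[(2S)-2-(tert-butyldimethylsilyloxy)propylidene]-4,5,7-trimethoxyindan-1-one | COc1cc(OC)c2c(c1OC)C/C(=C\[C@H](C)O[Si](C)(C)C(C)(C)C)C2=O
F10 | step 4 | 2-[(S)-2-(tert-butyldimethylsilyloxy)propyl]-4,5,7-trimethoxyindan-1-one | COc1cc(OC)c2c(c1OC)CC(C[C@H](C)O[Si](C)(C)C(C)(C)C)C2=O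
F11 | step 5 | 2-[(S)-2-(triethylsilyloxy)propyl]-4,5,7-trimethoxyindan-1-one | COc1cc(OC)c2c(c1OC)CC(C[C@H](C)O[Si](CC)(CC)CC)C2=O
F12 | step 5 | potassium enolate of F11 | COc1cc(OC)c2c(c1OC)CC(C[C@H](C)O[Si](CC)(CC)CC)=C2O[K]
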